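**Plan**

Locants follow carotenoid numbering: unprimed for the hydroxylated half (ring A, C1–C15), primed for the cyclohexadiene half (ring B). The target is all-E (3R)-3',4',7,8,7',8'-hexadehydro-β,β-caroten-3-ol.
Retrosynthesis: cut O–Si; then C10–C11 together with C9–CH3 (ring-A diyne + AlMe3 + C26 iodide); then C10'–C11' together with C9'–CH3 (ring-B diyne + AlMe3 + C12 diiodide); then C11=C12 and C11'=C12' back to the C10 dialdehyde. The diynes go back to the ring-A enol triflate (C6–C7) and to safranal (C7'≡C8', C8'–C9').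
Enabling feature: on the C9=C10 double bond, C9 carries a methyl group cis to C11 and is bonded to the C7≡C8 triple bond on ring A. This 2-methyl-1-en-3-yne end is the imprint of a syn CH3–Al addition to the terminal triple bond of a ring-bound buta-1,3-diyne, so the methyl group, the 9E geometry and the C10–C11 bond can be made in one flask from three components (the same holds at C9'/C10'/C11').
Forward: the ring-B diyne is joined to the C12 diiodide to give the C26 iodide; the ring-A diyne is then joined to it in the key step; desilylation ends the route. No ring is formed; both rings are bought.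
Stereochemistry: C3 (R) comes from (4R,6R)-actinol; 9E and 9'E from syn-carboalumination; 11E and 11'E from Takai olefination; 13E, 15E and 13'E from the dialdehyde; both couplings should proceed with retention.

Key step: step 10

Assumption: safranal, (2E,4E,6E)-2,7-dimethylocta-2,4,6-trienedial, (4R,6R)-actinol, 1,4-bis(trimethylsilyl)buta-1,3-diyne and (bromoethynyl)triisopropylsilane are taken as commercial; all polyenes and terminal diynes are handled under argon in the dark and used without storage.

**Route**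

Step 1
Reactants: 1 safranal (2,6,6-trimethylcyclohexa-1,3-diene-1-carbaldehyde)
Product: 2 1-ethynyl-2,6,6-trimethylcyclohexa-1,3-diene
Conditions: Me3SiCHN2, n-BuLi, THF, −78 °C → 23 °C
Reagents that add atoms: trimethylsilyldiazomethane, C[Si](C)(C)C=[N+]=[N-]
Why: Colvin rearrangement, in which lithiated trimethylsilyldiazomethane adds to the non-enolisable aldehyde, Peterson-type loss of silanolate and of N2 is followed by a 1,2-hydride shift to the terminal alkyne (C7'≡C8'), and the methanol-free medium avoids conjugate addition to the dienal.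

Step 2
Reactants: 2 1-ethynyl-2,6,6-trimethylcyclohexa-1,3-diene; 3 (bromoethynyl)tri(propan-2-yl)silane
Product: 4 tri(propan-2-yl)[4-(2,6,6-trimethylcyclohexa-1,3-dien-1-yl)buta-1,3-diyn-1-yl]silane
Conditions: CuCl (5 mol %), NH2OH·HCl (cat.), n-BuNH2, H2O/CH2Cl2, 0 °C
Reagents that add atoms: none
Why: Cadiot–Chodkiewicz coupling, in which the monovalent copper acetylide of 2 couples with the bromoalkyne to form C8'–C9' while the bulky silyl group suppresses homocoupling.

Step 3
Reactants: 4 tri(propan-2-yl)[4-(2,6,6-trimethylcyclohexa-1,3-dien-1-yl)buta-1,3-diyn-1-yl]silane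
Product: 5 1-(buta-1,3-diyn-1-yl)-2,6,6-trimethylcyclohexa-1,3-diene
Conditions: Bu4NF (1.1 equiv), wet THF, 0 °C; used at once as a solution
Reagents that add atoms: none
Why: fluoride-induced protodesilylation of the alkynylsilane, the only silicon group present, should release the terminal diyne cleanly.

Step 4
Reactants: 6 (2E,4E,6E)-2,7-dimethylocta-2,4,6-trienedial
Product: 7 (1E,3E,5E,7E,9E)-1,10-diiodo-3,8-dimethyldeca-1,3,5,7,9-pentaene
Conditions: CrCl2 (12 equiv), CHI3 (4 equiv), THF/1,4-dioxane, 0 °C → 23 °C, dark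
Reagents that add atoms: iodoform, IC(I)I
Why: twofold Takai iodo-olefination, in which the geminal dichromium species from CHI3 adds to each aldehyde and elimination through the less crowded arrangement should give the E iodovinyl group at C11 and at C11'.

Step 5
Reactants: 5 1-(buta-1,3-diyn-1-yl)-2,6,6-trimethylcyclohexa-1,3-diene; 7 (1E,3E,5E,7E,9E)-1,10-diiodo-3,8-dimethyldeca-1,3,5,7,9-pentaene (3 equiv)
Product: 9 1-[(3E,5E,7E,9E,11E,13E)-14-iodo-3,7,12-trimethyltetradeca-3,5,7,9,11,13-hexaen-1-yn-1-yl]-2,6,6-trimethylcyclohexa-1,3-diene, via alkenylalane 8 (not isolated)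
Conditions: AlMe3 (2 equiv), Cp2ZrCl2 (25 mol %), (CH2Cl)2, 0 → 23 °C; volatiles removed in vacuo; then 7 (3 equiv), Pd2(dba)3 (2.5 mol %), P(2-furyl)3 (10 mol %), ZnCl2 (30 mol %), THF/DMF, 23 °C, dark
Reagents that add atoms: trimethylaluminium, C[Al](C)C
Why: zirconium-catalysed syn-methylalumination of the terminal triple bond places CH3 on C9' and aluminium on C10' and so sets the 9'E alkene, and Negishi coupling with one iodovinyl end of 7, used in excess so that single coupling is statistically favoured and the surplus should be recoverable, forms C10'–C11' with retention.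

Step 6
Reactants: 10 (4R,6R)-4-hydroxy-2,2,6-trimethylcyclohexan-1-one (actinol)
Product: 11 (4R,6R)-4-{[tert-butyl(dimethyl)silyl]oxy}-2,2,6-trimethylcyclohexan-1-one
Conditions: TBSCl, imidazole, DMF, 23 °C
Reagents that add atoms: tert-butyl(chloro)dimethylsilane, CC(C)(C)[Si](C)(C)Cl
Why: standard silylation of the secondary alcohol, which leaves the carbinol stereocentre (the later C3) untouched.

Step 7
Reactants: 11 (4R,6R)-4-{[tert-butyl(dimethyl)silyl]oxy}-2,2,6-trimethylcyclohexan-1-one
Product: 13 (4R)-4-{[tert-butyl(dimethyl)silyl]oxy}-2,6,6-trimethylcyclohex-1-en-1-yl trifluoromethanesulfonate, via lithium enolate 12 (not isolated)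
Conditions: LiN(i-Pr)2, THF, −78 °C; then PhNTf2, −78 → 23 °C
Reagents that add atoms: N-phenylbis(trifluoromethanesulfonimide), O=S(=O)(N(c1ccccc1)S(=O)(=O)C(F)(F)F)C(F)(F)F
Why: the ketone has a single α-hydrogen, so deprotonation gives one tetrasubstituted enolate (the methyl-bearing stereocentre is erased on purpose) whose O-triflation gives the enol triflate with the silyloxy stereocentre unchanged.

Step 8
Reactants: 13 (4R)-4-{[tert-butyl(dimethyl)silyl]oxy}-2,6,6-trimethylcyclohex-1-en-1-yl trifluoromethanesulfonate; 14 1,4-bis(trimethylsilyl)buta-1,3-diyne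
Product: 17 tert-butyl(dimethyl){[(1R)-3,5,5-trimethyl-4-[4-(trimethylsilyl)buta-1,3-diyn-1-yl]cyclohex-3-en-1-yl]oxy}silane, via lithium diynide 15 (not isolated), via diynylzinc chloride 16 (not isolated)
Conditions: 14 (1.5 equiv), MeLi·LiBr, THF, 23 °C; ZnCl2, 0 °C; then 13, Pd(PPh3)4 (5 mol %), THF, 23 → 50 °C
Reagents that add atoms: none
Why: methyllithium removes one silyl group of 14, transmetalation to zinc gives a diynylzinc, and Negishi alkynylation of the hindered enol triflate under zerovalent palladium catalysis forms C6–C7.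

Step 9
Reactants: 17 tert-butyl(dimethyl){[(1R)-3,5,5-trimethyl-4-[4-(trimethylsilyl)buta-1,3-diyn-1-yl]cyclohex-3-en-1-yl]oxy}silane
Product: 18 {[(1R)-4-(buta-1,3-diyn-1-yl)-3,5,5-trimethylcyclohex-3-en-1-yl]oxy}(tert-butyl)dimethylsilane
Conditions: K2CO3 (cat.), MeOH/THF, 0 °C; used at once as a solution
Reagents that add atoms: none
Why: base-catalysed methanolysis cleaves the alkynyl C–Si bond selectively over the secondary silyl ether and releases the terminal diyne.

Step 10
Reactants: 18 {[(1R)-4-(buta-1,3-diyn-1-yl)-3,5,5-trimethylcyclohex-3-en-1-yl]oxy}(tert-butyl)dimethylsilane (1.3 equiv); 9 1-[(3E,5E,7E,9E,11E,13E)-14-iodo-3,7,12-trimethyltetradeca-3,5,7,9,11,13-hexaen-1-yn-1-yl]-2,6,6-trimethylcyclohexa-1,3-diene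
Product: 20 tert-butyldimethylsilyl ether of all-E (3R)-3',4',7,8,7',8'-hexadehydro-β,β-caroten-3-ol, via alkenylalane 19 (not isolated)
Conditions: 18, AlMe3 (2 equiv), Cp2ZrCl2 (25 mol %), (CH2Cl)2, 0 → 23 °C; volatiles removed in vacuo; then 9, Pd2(dba)3 (2.5 mol %), P(2-furyl)3 (10 mol %), ZnCl2 (30 mol %), THF/DMF, 23 °C, dark
Reagents that add atoms: trimethylaluminium, C[Al](C)C
Why: Cp2ZrCl2-catalysed syn-methylalumination adds CH3 to C9 and aluminium to the terminal C10 of diyne 18, so alkenylalane 19 carries CH3 and Al cis, which fixes the 9E geometry; in the same flask the alkenyl group passes from aluminium through zinc to the alkenylpalladium iodide formed from 9, and reductive elimination makes the C10–C11 bond with retention at both alkenyl carbons. The closest known reaction type is the zirconium-catalysed carboalumination followed by palladium- and zinc-catalysed alkenyl–alkenyl Negishi coupling used to assemble retinoid and carotenoid chains. No ring is closed and no stereocentre is formed; C3 is remote and silyl-protected. The step needs chemoselectivity for the terminal over the internal triple bond, which the fully substituted C6 of ring A with the flanking C1 gem-dimethyl and C5 methyl groups should secure by shielding C7≡C8, and regioselectivity for aluminium at C10, which the unsubstituted alkyne terminus should secure. The hexaene of 9 should keep its geometry because the coupling runs at 23 °C in the dark under a zerovalent palladium catalyst that couples vinyl iodides with retention.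

Step 11
Reactants: 20 tert-butyldimethylsilyl ether of all-E (3R)-3',4',7,8,7',8'-hexadehydro-β,β-caroten-3-ol
Product: 21 all-E (3R)-3',4',7,8,7',8'-hexadehydro-β,β-caroten-3-ol (CNP0250213.1)
Conditions: Bu4NF, THF, 23 °C, dark
Reagents that add atoms: none
Why: fluoride cleavage of the silyl ether should liberate the C3 alcohol with its R configuration intact and without touching the polyene.

**Compound list**

1 | safranal, 2,6,6-trimethylcyclohexa-1,3-diene-1-carbaldehyde | CC1=C(C=O)C(C)(C)CC=C1 | starting material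
2 | 1-ethynyl-2,6,6-trimethylcyclohexa-1,3-diene | CC1=C(C#C)C(C)(C)CC=C1 | intermediate
3 | (bromoethynyl)tri(propan-2-yl)silane | BrC#C[Si](C(C)C)(C(C)C)C(C)C | starting material
4 | tri(propan-2-yl)[4-(2,6,6-trimethylcyclohexa-1,3-dien-1-yl)buta-1,3-diyn-1-yl]silane | CC1=C(C#CC#C[Si](C(C)C)(C(C)C)C(C)C)C(C)(C)CC=C1 | intermediate
5 | 1-(buta-1,3-diyn-1-yl)-2,6,6-trimethylcyclohexa-1,3-diene | CC1=C(C#CC#C)C(C)(C)CC=C1 | intermediate
6 | (2E,4E,6E)-2,7-dimethylocta-2,4,6-trienedial | O=C/C(C)=C/C=C/C=C(C)/C=O | starting material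
7 | (1E,3E,5E,7E,9E)-1,10-diiodo-3,8-dimethyldeca-1,3,5,7,9-pentaene | I/C=C/C(C)=C/C=C/C=C(C)/C=C/I | intermediate
8 | dimethyl[(1E)-2-methyl-4-(2,6,6-trimethylcyclohexa-1,3-dien-1-yl)but-1-en-3-yn-1-yl]alumane | CC1=C(C#C/C(C)=C/[Al](C)C)C(C)(C)CC=C1 | intermediate
9 | 1-[(3E,5E,7E,9E,11E,13E)-14-iodo-3,7,12-trimethyltetradeca-3,5,7,9,11,13-hexaen-1-yn-1-yl]-2,6,6-trimethylcyclohexa-1,3-diene | CC1=C(C#C/C(C)=C/C=C/C(C)=C/C=C/C=C(C)/C=C/I)C(C)(C)CC=C1 | intermediate
10 | (4R,6R)-4-hydroxy-2,2,6-trimethylcyclohexan-1-one (actinol) | O=C1[C@H](C)C[C@@H](O)CC1(C)C | starting material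
11 | (4R,6R)-4-{[tert-butyl(dimethyl)silyl]oxy}-2,2,6-trimethylcyclohexan-1-one | O=C1[C@H](C)C[C@@H](O[Si](C)(C)C(C)(C)C)CC1(C)C | intermediate
12 | lithium (4R)-4-{[tert-butyl(dimethyl)silyl]oxy}-2,6,6-trimethylcyclohex-1-en-1-olate | [Li]OC1=C(C)C[C@@H](O[Si](C)(C)C(C)(C)C)CC1(C)C | intermediate
13 | (4R)-4-{[tert-butyl(dimethyl)silyl]oxy}-2,6,6-trimethylcyclohex-1-en-1-yl trifluoromethanesulfonate | O=S(=O)(OC1=C(C)C[C@@H](O[Si](C)(C)C(C)(C)C)CC1(C)C)C(F)(F)F | intermediate
14 | 1,4-bis(trimethylsilyl)buta-1,3-diyne | C[Si](C)(C)C#CC#C[Si](C)(C)C | starting material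
15 | [4-(trimethylsilyl)buta-1,3-diyn-1-yl]lithium | [Li]C#CC#C[Si](C)(C)C | intermediate
16 | chloro[4-(trimethylsilyl)buta-1,3-diyn-1-yl]zinc | Cl[Zn]C#CC#C[Si](C)(C)C | intermediate
17 | tert-butyl(dimethyl){[(1R)-3,5,5-trimethyl-4-[4-(trimethylsilyl)buta-1,3-diyn-1-yl]cyclohex-3-en-1-yl]oxy}silane | C[Si](C)(C)C#CC#CC1=C(C)C[C@@H](O[Si](C)(C)C(C)(C)C)CC1(C)C | intermediate
18 | {[(1R)-4-(buta-1,3-diyn-1-yl)-3,5,5-trimethylcyclohex-3-en-1-yl]oxy}(tert-butyl)dimethylsilane | C#CC#CC1=C(C)C[C@@H](O[Si](C)(C)C(C)(C)C)CC1(C)C | intermediate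
19 | [(1E)-4-[(4R)-4-{[tert-butyl(dimethyl)silyl]oxy}-2,6,6-trimethylcyclohex-1-en-1-yl]-2-methylbut-1-en-3-yn-1-yl]dimethylalumane | C[Al](C)/C=C(\C)C#CC1=C(C)C[C@@H](O[Si](C)(C)C(C)(C)C)CC1(C)C | intermediate
20 | tert-butyldimethylsilyl ether of all-E (3R)-3',4',7,8,7',8'-hexadehydro-β,β-caroten-3-ol | CC1=C(C#C/C(C)=C/C=C/C(C)=C/C=C/C=C(C)/C=C/C=C(\C)C#CC2=C(C)C[C@@H](O[Si](C)(C)C(C)(C)C)CC2(C)C)C(C)(C)CC=C1 | intermediate
21 | all-E (3R)-3',4',7,8,7',8'-hexadehydro-β,β-caroten-3-ol (CNP0250213.1) | CC1=C(C#C/C(C)=C/C=C/C(C)=C/C=C/C=C(C)/C=C/C=C(\C)C#CC2=C(C)C[C@@H](O)CC2(C)C)C(C)(C)CC=C1 | target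

**Count**

Total steps: 11. Longest linear sequence: 6 steps (10 → 21 through steps 6, 7, 8, 9, 10, 11; equally 1 → 21 through steps 1, 2, 3, 5, 10, 11).

**Steps most likely to fail**

Step 10. The acidic C–H of the conjugated diyne may be aluminated instead of the triple bond being methylated, the methyl group may add with incomplete regiocontrol, and slow transfer of the hindered alkenyl group from aluminium to palladium would leave the polyenyl iodide exposed to Lewis-acidic aluminium species and to geometric isomerisation. The fallback sets out from 18. Copper-catalysed methylboration (B2pin2, MeI, CuCl/Xantphos, NaOt-Bu, THF, 23 °C) places boron on the terminal carbon and methyl on C9 by syn addition and gives the isolable alkenyl pinacol boronate F1, whose geometry can be checked before use. Suzuki–Miyaura coupling of F1 with 9 (Pd(PPh3)4, aq. K3PO4, THF, 23 °C, dark) comes back to the route at 20.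

Step 5. The second iodovinyl end of 7 is as reactive as the first, so over-coupling to the symmetric bis-adduct and loss of material in a statistical mixture may occur, together with the same carboalumination problems as in step 10. The fallback sets out from 6 and 5. One-sided Takai olefination of 6 (CHI3 1 equiv, CrCl2, THF, 0 °C; the remaining aldehyde becomes less electrophilic once the first has turned into an iodovinyl group) gives the iodo-tetraenal F2. Copper-catalysed methylboration of 5 gives the alkenyl pinacol boronate F3. Suzuki–Miyaura coupling of F2 with F3 (Pd(PPh3)4, aq. K3PO4, THF, 23 °C) gives the C25 polyenynal F4, and Takai olefination of F4 (CrCl2, CHI3, THF/1,4-dioxane) comes back to the route at 9.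

Step 4. E selectivity may be incomplete at one or both new iodovinyl ends, and the light-sensitive diiodide may be lost while geometric isomers are separated. The fallback sets out from 6. Twofold Colvin homologation (Me3SiCHN2, n-BuLi, THF, −78 → 23 °C) gives the trienediyne F5. Twofold hydrozirconation with Cp2Zr(H)Cl (THF, 23 °C, dark) gives the bis(alkenylzirconocene chloride) F6, not isolated, in which both E geometries are set by syn addition of Zr–H. Iodinolysis with I2 at 0 °C comes back to the route at 7.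

**Further compounds**

F1 | step 10 | 2-[(1E)-4-[(4R)-4-{[tert-butyl(dimethyl)silyl]oxy}-2,6,6-trimethylcyclohex-1-en-1-yl]-2-methylbut-1-en-3-yn-1-yl]-4,4,5,5-tetramethyl-1,3,2-dioxaborolane | CC1(C)OB(/C=C(\C)C#CC2=C(C)C[C@@H](O[Si](C)(C)C(C)(C)C)CC2(C)C)OC1(C)C
F2 | step 5 | (2E,4E,6E,8E)-9-iodo-2,7-dimethylnona-2,4,6,8-tetraenal | O=C/C(C)=C/C=C/C=C(C)/C=C/I
F3 | step 5 | 4,4,5,5-tetramethyl-2-[(1E)-2-methyl-4-(2,6,6-trimethylcyclohexa-1,3-dien-1-yl)but-1-en-3-yn-1-yl]-1,3,2-dioxaborolane | CC1=C(C#C/C(C)=C/B2OC(C)(C)C(C)(C)O2)C(C)(C)CC=C1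
F4 | step 5 | (2E,4E,6E,8E,10E)-2,7,11-trimethyl-13-(2,6,6-trimethylcyclohexa-1,3-dien-1-yl)trideca-2,4,6,8,10-pentaen-12-ynal | CC1=C(C#C/C(C)=C/C=C/C(C)=C/C=C/C=C(C)/C=O)C(C)(C)CC=C1
F5 | step 4 | (3E,5E,7E)-3,8-dimethyldeca-3,5,7-triene-1,9-diyne | C#C/C(C)=C/C=C/C=C(C)/C#C
F6 | step 4 | [(1E,3E,5E,7E,9E)-3,8-dimethyldeca-1,3,5,7,9-pentaene-1,10-diyl]bis[chlorobis(cyclopentadienyl)zirconium], cyclopentadienyl rings drawn sigma-bonded | Cl[Zr](/C=C/C(C)=C/C=C/C=C(C)/C=C/[Zr](Cl)(C1C=CC=C1)C1C=CC=C1)(C1C=CC=C1)C1C=CC=C1
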